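**Retrosynthetic overview**
Germacrane locants: ring A = ten-membered carbocycle C1–C10; ring B = 3(2H)-furanone (O, C1, C2, C3, C4; the 1,4-epoxy bridge); ring C = α-methylene-γ-lactone (O, C6, C7, C11, C12; C13 = exocyclic CH2).
Last disconnection: the C8–O ester bond, made from (2R,3R)-epoxyangelic acid (from methyl angelate by Sharpless epoxidation).
Key disconnection C6–C7. The enabling feature is ring C: C13–C11=C7 is a 2-(alkoxycarbonyl)allyl unit with C7 as its γ-carbon and C6 is a carbinol carbon, so C6–C7 is an allylmetal/aldehyde bond. One CrCl2 operation closes ring A (bridged over ring B) and ring C and sets C6 and C7; the cis C9=C10 bond and planar ring B hold the two ends close.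
The bromo aldehyde precursor comes from Sonogashira union at C1–C10 of an ynone (C1–C6, C4 from (R)-citramalic acid) with a (Z)-vinyl iodide (C7–C13, C8 from asymmetric alkynylation), then gold-catalysed 5-endo closure of ring B.
Order of ring formation: side-chain epoxide (step 19, separate branch); ring B (step 13); rings A and C together (step 16).

Key step: step 16

Assumption: the face selectivities of the ProPhenol alkynylation (step 9) and the Sharpless epoxidation (step 19) follow the accepted empirical models; the ligand antipode would be exchanged if the opposite sense were found.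

**Ynone branch (C1–C6)**

Step 1
Reactants: 1 (R)-citramalic acid
Product: 2 2-[(4R)-2,2,4-trimethyl-5-oxo-1,3-dioxolan-4-yl]acetic acid
Conditions: 2,2-dimethoxypropane, TsOH·H2O (cat.), CH2Cl2, rt
Reagents that add atoms: 2,2-dimethoxypropane, COC(C)(C)OC
Why: Acid-catalysed acetonide (dioxolanone) formation engages only the α-hydroxy acid unit, which leaves the β-carboxyl group free and does not touch the stereocentre.

Step 2
Reactants: 2 2-[(4R)-2,2,4-trimethyl-5-oxo-1,3-dioxolan-4-yl]acetic acid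
Product: 3 (5R)-5-(2-hydroxyethyl)-2,2,5-trimethyl-1,3-dioxolan-4-one
Conditions: BH3·SMe2, THF, 0 °C → rt; MeOH quench
Reagents that add atoms: none
Why: Borane reduction is chemoselective for the free carboxylic acid over the dioxolanone carbonyl.

Step 3
Reactants: 3 (5R)-5-(2-hydroxyethyl)-2,2,5-trimethyl-1,3-dioxolan-4-one
Product: 4 (5R)-2,2,5-trimethyl-5-[2-(triethylsilyloxy)ethyl]-1,3-dioxolan-4-one
Conditions: Et3SiCl, imidazole, CH2Cl2, 0 °C
Reagents that add atoms: chlorotriethylsilane, CC[Si](Cl)(CC)CC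
Why: Standard silylation of the primary alcohol, done at once so that the alcohol cannot translactonise onto the dioxolanone.

Step 4
Reactants: 4 (5R)-2,2,5-trimethyl-5-[2-(triethylsilyloxy)ethyl]-1,3-dioxolan-4-one
Product: 5 (2R)-2-hydroxy-N-methoxy-N,2-dimethyl-4-(triethylsilyloxy)butanamide
Conditions: MeNH(OMe)·HCl, iPrMgCl, THF, −20 → 0 °C
Reagents that add atoms: N,O-dimethylhydroxylamine hydrochloride, CNOC.Cl
Why: Weinreb aminolysis of the activated dioxolanone ester by the magnesium amide opens the ring with loss of acetone and frees the tertiary hydroxyl.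

Step 5
Reactants: 5 (2R)-2-hydroxy-N-methoxy-N,2-dimethyl-4-(triethylsilyloxy)butanamide
Product: 6 (2R)-N-methoxy-N,2-dimethyl-4-(triethylsilyloxy)-2-(trimethylsilyloxy)butanamide
Conditions: Me3SiOTf, 2,6-lutidine, CH2Cl2, −78 °C
Reagents that add atoms: trimethylsilyl trifluoromethanesulfonate, C[Si](C)(C)OS(=O)(=O)C(F)(F)F
Why: Silyl triflate silylation caps the hindered tertiary alcohol so that the later hydroxy ynone cannot cyclise before the cross-coupling.

Step 6
Reactants: 6 (2R)-N-methoxy-N,2-dimethyl-4-(triethylsilyloxy)-2-(trimethylsilyloxy)butanamide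
Product: 7 (4R)-4-methyl-6-(triethylsilyloxy)-4-(trimethylsilyloxy)hex-1-yn-3-one
Conditions: HC≡CMgBr, THF, 0 °C; cold aq. NH4Cl
Reagents that add atoms: ethynylmagnesium bromide, C#C[Mg]Br
Why: Weinreb ketone synthesis: the chelated tetrahedral intermediate stops at single addition, and the cold quench keeps the liberated amine from adding to the terminal ynone.

**Vinyl iodide branch (C7–C13)**

Step 7
Reactants: 8 but-2-yn-1-ol
Product: 10 (Z)-3-iodobut-2-en-1-ol, via cyclic alkenylalanate 9 (not isolated)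
Conditions: Red-Al [NaAlH2(OCH2CH2OMe)2], THF, 0 °C → rt; then I2, THF, −78 °C
Reagents that add atoms: iodine, II
Why: Alkoxide-directed trans-hydroalumination of the propargylic alcohol puts aluminium on C3, and iodinolysis with retention gives the (Z)-iodoalkene.

Step 8
Reactants: 10 (Z)-3-iodobut-2-en-1-ol
Product: 11 (Z)-3-iodobut-2-enal
Conditions: MnO2, CH2Cl2, rt, dark; used crude
Reagents that add atoms: none
Why: Neutral allylic oxidation with MnO2, run without light or acid, should keep the Z geometry of the sensitive β-iodo enal.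

Step 9
Reactants: 11 (Z)-3-iodobut-2-enal; 12 methyl propiolate
Product: 14 methyl (4S,5Z)-4-hydroxy-6-iodohept-5-en-2-ynoate, via zinc acetylide 13 (not isolated)
Conditions: Me2Zn, (R,R)-ProPhenol (20 mol %), Ph3PO (40 mol %), toluene, 0–4 °C; aq. NH4Cl
Reagents that add atoms: none
Why: Trost dinuclear zinc–ProPhenol asymmetric alkynylation of an enal: the chiral catalyst delivers acetylide 13 to one aldehyde face and so sets C8 (4S in 14).

Step 10
Reactants: 14 methyl (4S,5Z)-4-hydroxy-6-iodohept-5-en-2-ynoate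
Product: 15 methyl (4S,5Z)-4-(tert-butyldimethylsilyloxy)-6-iodohept-5-en-2-ynoate
Conditions: tBuMe2SiCl, imidazole, DMF, 0 °C
Reagents that add atoms: tert-butyldimethylsilyl chloride, CC(C)(C)[Si](C)(C)Cl
Why: Silylation under imidazole conditions protects the γ-hydroxy ynoate before base can isomerise it.

Step 11
Reactants: 15 methyl (4S,5Z)-4-(tert-butyldimethylsilyloxy)-6-iodohept-5-en-2-ynoate
Product: 17 methyl (2Z,4R,5Z)-4-(tert-butyldimethylsilyloxy)-2-(hydroxymethyl)-6-iodohepta-2,5-dienoate, via vinylalane 16 (not isolated)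
Conditions: iBu2AlH, N-methylmorpholine N-oxide, THF, 0 °C; then CH2O (monomeric, from paraformaldehyde), −20 °C → rt
Reagents that add atoms: formaldehyde, C=O
Why: Conjugate syn-hydroalumination of the ynoate (vinylalumination) gives α-aluminio acrylate 16, which adds to formaldehyde with retention and so installs C13 on C11; the C8 centre is untouched (its descriptor changes only through CIP priorities).

**Fragment union and ring B**

Step 12
Reactants: 7 (4R)-4-methyl-6-(triethylsilyloxy)-4-(trimethylsilyloxy)hex-1-yn-3-one; 17 methyl (2Z,4R,5Z)-4-(tert-butyldimethylsilyloxy)-2-(hydroxymethyl)-6-iodohepta-2,5-dienoate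
Product: 18 methyl (2Z,4S,5Z,10R)-4-(tert-butyldimethylsilyloxy)-2-(hydroxymethyl)-6,10-dimethyl-9-oxo-12-(triethylsilyloxy)-10-(trimethylsilyloxy)dodeca-2,5-dien-7-ynoate
Conditions: Pd(PPh3)4 (5 mol %), CuI (10 mol %), iPr2NEt, THF, 0 °C → rt
Reagents that add atoms: none
Why: Sonogashira coupling forms C1–C10 with retention of the Z geometry; a hindered tertiary amine at low temperature is chosen to spare the terminal ynone.

Step 13
Reactants: 18 methyl (2Z,4S,5Z,10R)-4-(tert-butyldimethylsilyloxy)-2-(hydroxymethyl)-6,10-dimethyl-9-oxo-12-(triethylsilyloxy)-10-(trimethylsilyloxy)dodeca-2,5-dien-7-ynoate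
Product: 20 methyl (2Z,4S,5Z)-4-(tert-butyldimethylsilyloxy)-6-[(5R)-5-(2-hydroxyethyl)-5-methyl-4-oxo-4,5-dihydrofuran-2-yl]-2-(hydroxymethyl)hepta-2,5-dienoate, via triol ynone 19 (not isolated)
Conditions: PPTS (0.2 equiv), MeOH, 0 °C → rt; then AuCl3 (5 mol %), CH2Cl2–MeOH, rt
Reagents that add atoms: none
Why: Mild acidic methanolysis removes the Me3Si and Et3Si ethers but not the secondary tBuMe2Si ether, and gold-catalysed 5-endo-dig oxa-cyclisation of the 4-hydroxy ynone (tertiary OH onto C1) closes ring B.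

Step 14
Reactants: 20 methyl (2Z,4S,5Z)-4-(tert-butyldimethylsilyloxy)-6-[(5R)-5-(2-hydroxyethyl)-5-methyl-4-oxo-4,5-dihydrofuran-2-yl]-2-(hydroxymethyl)hepta-2,5-dienoate
Product: 21 methyl (2E,4S,5Z)-2-(bromomethyl)-4-(tert-butyldimethylsilyloxy)-6-[(5R)-5-(2-hydroxyethyl)-5-methyl-4-oxo-4,5-dihydrofuran-2-yl]hepta-2,5-dienoate
Conditions: NBS premixed with Me2S, CH2Cl2, −30 → 0 °C
Reagents that add atoms: N-bromosuccinimide, O=C1CCC(=O)N1Br
Why: Corey–Kim halogenation converts allylic alcohols to bromides under neutral conditions, while the saturated primary alcohol is returned unchanged on work-up.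

Step 15
Reactants: 21 methyl (2E,4S,5Z)-2-(bromomethyl)-4-(tert-butyldimethylsilyloxy)-6-[(5R)-5-(2-hydroxyethyl)-5-methyl-4-oxo-4,5-dihydrofuran-2-yl]hepta-2,5-dienoate
Product: 22 methyl (2E,4S,5Z)-2-(bromomethyl)-4-(tert-butyldimethylsilyloxy)-6-[(5R)-5-methyl-4-oxo-5-(2-oxoethyl)-4,5-dihydrofuran-2-yl]hepta-2,5-dienoate
Conditions: Dess–Martin periodinane, NaHCO3, CH2Cl2, 0 °C → rt; used crude
Reagents that add atoms: none
Why: Buffered Dess–Martin oxidation gives the β-alkoxy aldehyde without touching the allylic bromide or causing retro-oxa-Michael opening of ring B.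

**Key step and endgame**

Step 16
Reactants: 22 methyl (2E,4S,5Z)-2-(bromomethyl)-4-(tert-butyldimethylsilyloxy)-6-[(5R)-5-methyl-4-oxo-5-(2-oxoethyl)-4,5-dihydrofuran-2-yl]hepta-2,5-dienoate
Product: 25 (4R,6S,7R,8S,9Z)-8-(tert-butyldimethylsilyloxy)-1,4-epoxy-3-oxogermacra-1,9,11(13)-trien-12,6-olide, via allylchromium species 23 (not isolated), via hydroxy ester 24 (not isolated)
Conditions: CrCl2 (8 equiv), THF–DMF (4:1), syringe-pump addition of 22 (final 0.003 M), rt; aq. NH4Cl; then TsOH·H2O (cat.), CH2Cl2, rt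
Reagents that add atoms: none
Why: Two equivalents of CrCl2 (divalent chromium) reduce the allylic bromide to the σ-allylchromium species 23 (trivalent chromium on C13), which adds through its γ-carbon C7 to the C6 aldehyde in a six-membered chair-like transition state, and the resulting γ-hydroxy ester 24 lactonises onto the C12 methyl ester. The closest known reaction type is the Nozaki–Hiyama–Kishi (chromium-mediated Barbier) allylation of aldehydes with 2-(bromomethyl)alk-2-enoates, including its intramolecular use to close ten-membered germacranolide rings together with the α-methylene lactone. Ring A closes in an exo-trig mode on the aldehyde carbonyl (10-exo counted through C2 and C3, 9-exo counted through the ring B oxygen; the aldehyde oxygen and C11 stay outside the new ring), and ring C closes by 5-exo-trig acyl substitution of the C6 oxygen at C12 with loss of methanol. C6 and C7 should arise 6,7-anti (trans-fused lactone, 6S,7R) from the chair in which both ring tethers (C5 on the aldehyde, C8 on the γ-carbon) are pseudo-equatorial; the C7 face is set by the existing C8 centre, because allylic 1,3-strain puts C8–H in the plane of C7=C11, the silyloxy group outside and ring carbon C9 anti to the incoming aldehyde, which makes H7 and H8 cis. The step needs aldehyde selectivity over the ring B ketone and the ester (inherent to organochromium reagents), ring closure over oligomerisation (high dilution; the cis C9=C10 bond and planar ring B hold C6 near C7), and no 1,4-elimination of the C8 oxygen (a silyl ether is a poor leaving group).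

Step 17
Reactants: 25 (4R,6S,7R,8S,9Z)-8-(tert-butyldimethylsilyloxy)-1,4-epoxy-3-oxogermacra-1,9,11(13)-trien-12,6-olide
Product: 26 (4R,6S,7S,8S,9Z)-8-hydroxy-1,4-epoxy-3-oxogermacra-1,9,11(13)-trien-12,6-olide
Conditions: HF·pyridine, pyridine, THF, 0 °C → rt
Reagents that add atoms: none
Why: Buffered fluoride desilylation frees the C8 alcohol without base that could add to the α-methylene lactone; no stereocentre changes in space (the C7 descriptor changes only through CIP priorities).

**Side chain**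

Step 18
Reactants: 27 methyl angelate
Product: 28 (Z)-2-methylbut-2-en-1-ol
Conditions: iBu2AlH, CH2Cl2, −78 °C; Rochelle salt work-up
Reagents that add atoms: none
Why: Low-temperature hydride reduction of the ester to the allylic alcohol should keep the Z geometry.

Step 19
Reactants: 28 (Z)-2-methylbut-2-en-1-ol
Product: 29 [(2S,3R)-2,3-dimethyloxiran-2-yl]methanol
Conditions: Ti(OiPr)4, L-(+)-diisopropyl tartrate, tBuOOH, 4 Å molecular sieves, CH2Cl2, −20 °C
Reagents that add atoms: tert-butyl hydroperoxide, CC(C)(C)OO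
Why: Sharpless asymmetric epoxidation is stereospecific (Z alkene gives the angelate-type epoxide), and the L-(+)-tartrate is expected by the Sharpless face rule to give the (2S,3R) epoxy alcohol, which sets both epoxide centres.

Step 20
Reactants: 29 [(2S,3R)-2,3-dimethyloxiran-2-yl]methanol
Product: 31 (2R,3R)-2,3-dimethyloxirane-2-carboxylic acid, via epoxy aldehyde 30 (not isolated)
Conditions: PhI(OAc)2 (2.2 equiv), TEMPO (cat.), MeCN–H2O, rt
Reagents that add atoms: water, O
Why: TEMPO/PhI(OAc)2 oxidation takes the primary alcohol through the aldehyde hydrate to the acid; the quaternary C2 cannot epimerise.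

Step 21
Reactants: 26 (4R,6S,7S,8S,9Z)-8-hydroxy-1,4-epoxy-3-oxogermacra-1,9,11(13)-trien-12,6-olide; 31 (2R,3R)-2,3-dimethyloxirane-2-carboxylic acid
Product: 33 (4R,6S,7R,8S,9Z)-1,4-epoxy-3-oxogermacra-1,9,11(13)-trien-12,6-olid-8-yl (2R,3R)-2,3-dimethyloxirane-2-carboxylate (target), via mixed anhydride 32 (not isolated)
Conditions: 2,4,6-trichlorobenzoyl chloride, Et3N, toluene, rt; then 26, DMAP, toluene, rt → 40 °C
Reagents that add atoms: none
Why: Yamaguchi esterification acylates the hindered allylic C8 alcohol through mixed anhydride 32 with retention at every stereocentre.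

**Compound list**
1 | (R)-citramalic acid, (2R)-2-hydroxy-2-methylbutanedioic acid | OC(=O)C[C@@](C)(O)C(=O)O | starting material
2 | 2-[(4R)-2,2,4-trimethyl-5-oxo-1,3-dioxolan-4-yl]acetic acid | OC(=O)C[C@@]1(C)OC(C)(C)OC1=O | intermediate
3 | (5R)-5-(2-hydroxyethyl)-2,2,5-trimethyl-1,3-dioxolan-4-one | OCC[C@@]1(C)OC(C)(C)OC1=O | intermediate
4 | (5R)-2,2,5-trimethyl-5-[2-(triethylsilyloxy)ethyl]-1,3-dioxolan-4-one | CC[Si](CC)(CC)OCC[C@@]1(C)OC(C)(C)OC1=O | intermediate
5 | (2R)-2-hydroxy-N-methoxy-N,2-dimethyl-4-(triethylsilyloxy)butanamide | CC[Si](CC)(CC)OCC[C@@](C)(O)C(=O)N(C)OC | intermediate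
6 | (2R)-N-methoxy-N,2-dimethyl-4-(triethylsilyloxy)-2-(trimethylsilyloxy)butanamide | CC[Si](CC)(CC)OCC[C@@](C)(O[Si](C)(C)C)C(=O)N(C)OC | intermediate
7 | (4R)-4-methyl-6-(triethylsilyloxy)-4-(trimethylsilyloxy)hex-1-yn-3-one | CC[Si](CC)(CC)OCC[C@@](C)(O[Si](C)(C)C)C(=O)C#C | intermediate
8 | but-2-yn-1-ol | CC#CCO | starting material
9 | cyclic sodium alkenylalanate (Al bound to O1 and C3 of the butenol, two 2-methoxyethoxy ligands) | CC1=CCO[Al-]1(OCCOC)OCCOC.[Na+] | intermediate
10 | (Z)-3-iodobut-2-en-1-ol | I/C(C)=C\CO | intermediate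
11 | (Z)-3-iodobut-2-enal | I/C(C)=C\C=O | intermediate
12 | methyl propiolate | C#CC(=O)OC | starting material
13 | methyl 3-(methylzincio)prop-2-ynoate (zinc acetylide) | C[Zn]C#CC(=O)OC | intermediate
14 | methyl (4S,5Z)-4-hydroxy-6-iodohept-5-en-2-ynoate | I/C(C)=C\[C@H](O)C#CC(=O)OC | intermediate
15 | methyl (4S,5Z)-4-(tert-butyldimethylsilyloxy)-6-iodohept-5-en-2-ynoate | I/C(C)=C\[C@H](O[Si](C)(C)C(C)(C)C)C#CC(=O)OC | intermediate
16 | methyl (2E,4R,5Z)-4-(tert-butyldimethylsilyloxy)-2-(diisobutylalumanyl)-6-iodohepta-2,5-dienoate (vinylalane) | I/C(C)=C\[C@H](O[Si](C)(C)C(C)(C)C)/C=C(/[Al](CC(C)C)CC(C)C)C(=O)OC | intermediate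
17 | methyl (2Z,4R,5Z)-4-(tert-butyldimethylsilyloxy)-2-(hydroxymethyl)-6-iodohepta-2,5-dienoate | I/C(C)=C\[C@H](O[Si](C)(C)C(C)(C)C)/C=C(/CO)C(=O)OC | intermediate
18 | methyl (2Z,4S,5Z,10R)-4-(tert-butyldimethylsilyloxy)-2-(hydroxymethyl)-6,10-dimethyl-9-oxo-12-(triethylsilyloxy)-10-(trimethylsilyloxy)dodeca-2,5-dien-7-ynoate | CC[Si](CC)(CC)OCC[C@@](C)(O[Si](C)(C)C)C(=O)C#C/C(C)=C\[C@H](O[Si](C)(C)C(C)(C)C)/C=C(/CO)C(=O)OC | intermediate
19 | methyl (2Z,4S,5Z,10R)-4-(tert-butyldimethylsilyloxy)-10,12-dihydroxy-2-(hydroxymethyl)-6,10-dimethyl-9-oxododeca-2,5-dien-7-ynoate (triol ynone) | OCC[C@@](C)(O)C(=O)C#C/C(C)=C\[C@H](O[Si](C)(C)C(C)(C)C)/C=C(/CO)C(=O)OC | intermediate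
20 | methyl (2Z,4S,5Z)-4-(tert-butyldimethylsilyloxy)-6-[(5R)-5-(2-hydroxyethyl)-5-methyl-4-oxo-4,5-dihydrofuran-2-yl]-2-(hydroxymethyl)hepta-2,5-dienoate | OCC[C@@]1(C)OC(=CC1=O)/C(C)=C\[C@H](O[Si](C)(C)C(C)(C)C)/C=C(/CO)C(=O)OC | intermediate
21 | methyl (2E,4S,5Z)-2-(bromomethyl)-4-(tert-butyldimethylsilyloxy)-6-[(5R)-5-(2-hydroxyethyl)-5-methyl-4-oxo-4,5-dihydrofuran-2-yl]hepta-2,5-dienoate | OCC[C@@]1(C)OC(=CC1=O)/C(C)=C\[C@H](O[Si](C)(C)C(C)(C)C)/C=C(/CBr)C(=O)OC | intermediate
22 | methyl (2E,4S,5Z)-2-(bromomethyl)-4-(tert-butyldimethylsilyloxy)-6-[(5R)-5-methyl-4-oxo-5-(2-oxoethyl)-4,5-dihydrofuran-2-yl]hepta-2,5-dienoate | O=CC[C@@]1(C)OC(=CC1=O)/C(C)=C\[C@H](O[Si](C)(C)C(C)(C)C)/C=C(/CBr)C(=O)OC | intermediate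
23 | σ-allylchromium dichloride derived from 22 (trivalent chromium on C13 in place of bromine) | O=CC[C@@]1(C)OC(=CC1=O)/C(C)=C\[C@H](O[Si](C)(C)C(C)(C)C)/C=C(/C[Cr](Cl)Cl)C(=O)OC | intermediate
24 | methyl 2-[(4R,6S,7R,8S,9Z)-8-(tert-butyldimethylsilyloxy)-6-hydroxy-1,4-epoxy-3-oxogermacra-1,9-dien-7-yl]prop-2-enoate (hydroxy ester) | O[C@H]1C[C@@]2(C)OC(=CC2=O)/C(C)=C\[C@H](O[Si](C)(C)C(C)(C)C)[C@@H]1C(=C)C(=O)OC | intermediate
25 | (4R,6S,7R,8S,9Z)-8-(tert-butyldimethylsilyloxy)-1,4-epoxy-3-oxogermacra-1,9,11(13)-trien-12,6-olide | C=C1C(=O)O[C@H]2C[C@@]3(C)OC(=CC3=O)/C(C)=C\[C@H](O[Si](C)(C)C(C)(C)C)[C@H]12 | intermediate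
26 | (4R,6S,7S,8S,9Z)-8-hydroxy-1,4-epoxy-3-oxogermacra-1,9,11(13)-trien-12,6-olide | C=C1C(=O)O[C@H]2C[C@@]3(C)OC(=CC3=O)/C(C)=C\[C@H](O)[C@H]12 | intermediate
27 | methyl angelate, methyl (Z)-2-methylbut-2-enoate | C/C=C(/C)C(=O)OC | starting material
28 | (Z)-2-methylbut-2-en-1-ol | C/C=C(/C)CO | intermediate
29 | [(2S,3R)-2,3-dimethyloxiran-2-yl]methanol | OC[C@]1(C)O[C@@H]1C | intermediate
30 | (2R,3R)-2,3-dimethyloxirane-2-carbaldehyde | O=C[C@]1(C)O[C@@H]1C | intermediate
31 | (2R,3R)-2,3-dimethyloxirane-2-carboxylic acid | OC(=O)[C@]1(C)O[C@@H]1C | intermediate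
32 | (2R,3R)-2,3-dimethyloxirane-2-carboxylic 2,4,6-trichlorobenzoic anhydride | O=C(OC(=O)c1c(Cl)cc(Cl)cc1Cl)[C@]2(C)O[C@@H]2C | intermediate
33 | (4R,6S,7R,8S,9Z)-1,4-epoxy-3-oxogermacra-1,9,11(13)-trien-12,6-olid-8-yl (2R,3R)-2,3-dimethyloxirane-2-carboxylate | C=C1C(=O)O[C@H]2C[C@@]3(C)OC(=CC3=O)/C(C)=C\[C@H](OC(=O)[C@]3(C)O[C@@H]3C)[C@H]12 | target

**Step count**
Total: 21 steps. Longest linear sequence: 13 steps (steps 1–6, 12–17, 21).

**Steps most likely to fail**

Step 16 (key step). Ring closure across the furanone-bridged ring may be slow, so that oligomerisation, simple reduction of the allylic bromide or 1,4-elimination of the C8 oxygen compete; the aldehyde may also add to the wrong face of C7. The fallback closes the ten-membered ring on the flexible open-chain ynone and forms ring B afterwards by transannular cyclisation. It sets out from 18: Corey–Kim bromination (NBS, Me2S) of its only free hydroxyl should give the open-chain bromo ynone F1. Swern conditions ((COCl)2, DMSO; iPr2NEt), which oxidise primary triethylsilyl ethers directly, should give the bromo aldehyde F2. CrCl2 under high dilution followed by catalytic TsOH should give the ten-membered enynone lactone F3. AuCl3 in MeOH–CH2Cl2 should then remove the Me3Si group and effect transannular 5-endo oxa-cyclisation, which returns to the route at 25.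

Step 12. The amine base may add to the terminal ynone 7 and copper may promote its homocoupling before cross-coupling occurs. The fallback replaces the Sonogashira reaction by an amine-free and copper-free Stille coupling. It sets out from 7: Bu3SnOMe (neat, methanol removed under vacuum) should give the alkynylstannane F4, and coupling of F4 with 17 (Pd2(dba)3, AsPh3, DMF, rt) returns to the route at 18.

Step 9. The β-iodo enal may isomerise from Z to E at the Lewis acidic zinc centres, or catalyst control may be incomplete, giving 14 of low geometric or enantiomeric purity. The fallback separates C–C bond formation from the setting of C8. It sets out from 11: addition of the lithium acetylide of 12 (LiN(SiMe3)2, THF, −78 °C) should give the racemic propargylic alcohol F5. Dess–Martin oxidation should give the cross-conjugated ynone F6. Reduction with (S)-Me-CBS oxazaborolidine and catecholborane at −78 °C (alkyne as the small group) returns to the route at 14.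

**Further compounds**
F1 | step 16 | methyl (2E,4S,5Z,10R)-2-(bromomethyl)-4-(tert-butyldimethylsilyloxy)-6,10-dimethyl-9-oxo-12-(triethylsilyloxy)-10-(trimethylsilyloxy)dodeca-2,5-dien-7-ynoate | CC[Si](CC)(CC)OCC[C@@](C)(O[Si](C)(C)C)C(=O)C#C/C(C)=C\[C@H](O[Si](C)(C)C(C)(C)C)/C=C(/CBr)C(=O)OC
F2 | step 16 | methyl (2E,4S,5Z,10R)-2-(bromomethyl)-4-(tert-butyldimethylsilyloxy)-6,10-dimethyl-9,12-dioxo-10-(trimethylsilyloxy)dodeca-2,5-dien-7-ynoate | O=CC[C@@](C)(O[Si](C)(C)C)C(=O)C#C/C(C)=C\[C@H](O[Si](C)(C)C(C)(C)C)/C=C(/CBr)C(=O)OC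
F3 | step 16 | (4R,6S,7R,8S,9Z)-8-(tert-butyldimethylsilyloxy)-3-oxo-4-(trimethylsilyloxy)germacra-9,11(13)-dien-1-yn-12,6-olide | C=C1C(=O)O[C@H]2C[C@@](C)(O[Si](C)(C)C)C(=O)C#C/C(C)=C\[C@H](O[Si](C)(C)C(C)(C)C)[C@H]12
F4 | step 12 | (4R)-4-methyl-1-(tributylstannyl)-6-(triethylsilyloxy)-4-(trimethylsilyloxy)hex-1-yn-3-one | CC[Si](CC)(CC)OCC[C@@](C)(O[Si](C)(C)C)C(=O)C#C[Sn](CCCC)(CCCC)CCCC
F5 | step 9 | methyl (5Z)-4-hydroxy-6-iodohept-5-en-2-ynoate (racemic) | I/C(C)=C\C(O)C#CC(=O)OC
F6 | step 9 | methyl (5Z)-6-iodo-4-oxohept-5-en-2-ynoate | I/C(C)=C\C(=O)C#CC(=O)OC
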